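The earlier runs and the new flask are simulated from invented constants, and the scatter is random.

Late in the beta run, at 40.0 h, adduct has sunk to 13.5 % and target has risen to 39.2 %, yet at 0.417 h adduct already stood at 45.7 %. Filling is quick and draining slow, so look for the peak near where the net rate of filling reaches zero.

all flasks: substrate 0.80 M

|  | reagent | capture agent | remark | time |
|---|---|---|---|---|
| beta | 0.88 M | 0.040 M | run made earlier |  |
| theta | 0.88 M | 0.060 M | run made earlier |  |
| flask | 0.880 M | 0.0800 M |  | 40 h |

| run | time / h | adduct / % | target / % |
|---|---|---|---|
| beta | 0.417 | 45.7 | 1.3 |
| beta | 2.00 | 46.9 | 1.8 |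
| beta | 8.00 | 37.0 | 13.4 |
| beta | 40.0 | 13.5 | 39.2 |
| theta | 0.417 | 49.3 | 1.8 |
| theta | 2.00 | 44.2 | 4.8 |
| theta | 8.00 | 36.5 | 11.4 |
| theta | 40.0 | 17.0 | 38.7 |

(readings scatter by 1 percentage point)

- what was read earlier has a scatter of 1 percentage point, one standard deviation

1. the best time, 40 h at the latest, for adduct
2. the amount of adduct, in percent of the substrate charged, at that time

Call the forward rate at the start one. As adduct forms, that rate shrinks by the fraction of substrate still free and by the fraction of reagent still free, while the backward run grows to meet it. Take adduct over free substrate times free reagent, counting target as used substrate. The four readings of the beta and theta runs up to 2.00 h average 1.87 /M, with their scatter. This is the balance quotient, the equilibrium constant of adduct formation, where the net rate is zero.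

I leave capture agent out of it, and the quotient then gives the new flask a reckoned ceiling of 48.1 % adduct. There the substrate factor is 51.9 % and the reagent factor 56.3 %, leaving 29.2 % of the starting forward rate, and the backward run cancels that remainder. I put the peak near 0.417 h.

The forecast says 50 % (47 % to 54 %) at 0.7 h (0.3 h to 2 h), above my ceiling: “That fits capture of a by-product that pulls the equilibrium forward”.

The flask gives 47.4 % at 0.453 h, so the forecast's amount holds within its tolerance and its time is too late by a factor of 1.55.

    adduct → target (k = 0.0480 /h)
    target ⇌ isomer of the product (K = 0.330, k = 0.340 /h)
    substrate + reagent ⇌ adduct (K = 1.90 /M, k = 8.50 /M/h)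
    capture agent + adduct → trapped intermediate (k = 0.180 /M/h)

At that time the flask holds 51.5 % substrate and 55.9 % of the reagent charge, and 1.87 /M applied to these gives 47.4 % adduct. The backward run from adduct holds the peak down: the run without it reaches 88.0 % instead of 47.4 %, while the capture path makes no difference to it.

With 1.5 M of reagent, 1.87 /M gives a ceiling of 64.8 %; that flask peaks at 63.9 %.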